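**Plan**
- Retrosynthesis: the two ring B methoxymethyl (MOM) ethers come off last. Ring A and the pyran ring are then opened together by cutting C4a–C5, C6–C7, C7–C8 and C4a–C8a, which leads to the acyclic α-diazo dienone 28 carrying an ethynyl ether on O1.
- 28 is cut further at the diazo group, at C7–C5 (alkenyllithium + Weinreb amide), at O1–C8a (alkoxide + trichloroethylene) and at C3–C4 (Michael addition to methyl acrylate), back to ring B arylacetic acid 8. Acid 8 comes from 2,4-dihydroxybenzaldehyde by O-prenylation, aromatic Claisen rearrangement and one-carbon homologation.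
- Forward: ring B is dressed first (steps 1–6), the chain is joined in the order C3–C4, O1–C8a, C7–C5 (steps 8, 11, 15), and the pyran ring and ring A arise together in step 17.
- Stereochemistry: the only stereocentre, C3 (R), is set in step 8 by the (R)-4-benzyloxazolidinone auxiliary and is a spectator afterwards.
- Enabling feature: ring A is a resorcinol ring whose two oxygens (O1 on C8a, OH on C7) are meta, with C4a carbon-substituted, C6 carrying the tert-alkyl group and C5/C8 unsubstituted. This is the pattern a vinylketene/ynol ether benzannulation delivers when the ynol oxygen is O1.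

Key step: step 17

Remark: the SMILES is read as the (3R)-isoflavan (CIP order at C3: C2 > C1′ > C4 > H); chroman numbering (O1, C2, C3, C4, C4a, C5–C8, C8a; ring B primed) is used for all open-chain intermediates as well.
Abbreviation: Ar = 2,4-bis(methoxymethoxy)-5-(2-methylbut-3-en-2-yl)phenyl.

**Route**

Step 1
Reactants: 1 2,4-dihydroxybenzaldehyde; 2 prenyl bromide (1-bromo-3-methylbut-2-ene)
Product: 3 2-hydroxy-4-(3-methylbut-2-enyloxy)benzaldehyde
Conditions: K2CO3, acetone, reflux
Reagents that add atoms: none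
Why: Williamson etherification should take place at the 4-OH only, because the 2-OH is held in a hydrogen bond to the formyl group and is the poorer nucleophile.

Step 2
Reactants: 3 2-hydroxy-4-(3-methylbut-2-enyloxy)benzaldehyde
Product: 4 2-(methoxymethoxy)-4-(3-methylbut-2-enyloxy)benzaldehyde
Conditions: MOMCl, i-Pr2NEt, CH2Cl2, 0 → 40 °C
Reagents that add atoms: chloromethyl methyl ether, COCCl
Why: Acetal protection (O-alkylation) of the remaining phenol removes the chelate that would steer the coming rearrangement to C3 and installs a group that is stable to the basic, reducing and photochemical steps ahead.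

Step 3
Reactants: 4 2-(methoxymethoxy)-4-(3-methylbut-2-enyloxy)benzaldehyde
Product: 5 4-hydroxy-2-(methoxymethoxy)-5-(2-methylbut-3-en-2-yl)benzaldehyde
Conditions: PhNEt2, 190 °C, sealed tube, degassed
Reagents that add atoms: none
Why: Aromatic Claisen rearrangement ([3,3] shift, then rearomatisation) should deliver the inverted 1,1-dimethylallyl group to C5, the ortho position not wedged between the two oxygen substituents, as is known for 2-alkoxy-4-prenyloxybenzaldehydes.

Step 4
Reactants: 5 4-hydroxy-2-(methoxymethoxy)-5-(2-methylbut-3-en-2-yl)benzaldehyde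
Product: 6 2,4-bis(methoxymethoxy)-5-(2-methylbut-3-en-2-yl)benzaldehyde (Ar–CHO)
Conditions: NaH, MOMCl, DMF, 0 °C → rt
Reagents that add atoms: chloromethyl methyl ether, COCCl
Why: The hindered but acidic (para-formyl) phenol is alkylated as its sodium phenoxide (Williamson-type MOM protection), so both ring B oxygens carry the same base-stable group.

Step 5
Reactants: 6 Ar–CHO
Product: 7 Ar-acetonitrile (Ar–CH2CN)
Conditions: TosMIC, KOt-Bu, DME, −30 °C → rt; then MeOH, reflux
Reagents that add atoms: p-toluenesulfonylmethyl isocyanide (TosMIC), Cc1ccc(S(=O)(=O)C[N+]#[C-])cc1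
Why: Van Leusen reductive cyanation converts an aromatic aldehyde into the homologous arylacetonitrile in one basic operation that the acetals and the hindered vinyl group tolerate.

Step 6
Reactants: 7 Ar–CH2CN
Product: 8 Ar-acetic acid (Ar–CH2CO2H)
Conditions: KOH, EtOH/H2O, reflux; then 1 M HCl to pH 3–4, 0 °C
Reagents that add atoms: potassium hydroxide, [K+].[OH-]; water, O
Why: Alkaline nitrile hydrolysis gives the carboxylate without touching the MOM ethers, which should survive the brief cold acidification.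

Step 7
Reactants: 8 Ar–CH2CO2H; 9 (R)-4-benzyl-1,3-oxazolidin-2-one
Product: 11 (4R)-4-benzyl-3-(Ar-acetyl)-1,3-oxazolidin-2-one, via mixed pivalic anhydride 10 (not isolated)
Conditions: t-BuCOCl, Et3N, THF, −20 °C; then 9, LiCl, rt
Reagents that add atoms: none
Why: N-acylation of the oxazolidinone by the mixed anhydride (LiCl/Et3N-mediated acyl transfer) occurs at the less hindered arylacetyl carbonyl and attaches the chiral auxiliary.

Step 8
Reactants: 11 (4R)-4-benzyl-3-(Ar-acetyl)-1,3-oxazolidin-2-one; 12 methyl acrylate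
Product: 14 methyl (4R)-4-Ar-5-[(4R)-4-benzyl-2-oxo-1,3-oxazolidin-3-yl]-5-oxopentanoate, via Ti(Oi-Pr)Cl2 Z-enolate 13 (not isolated)
Conditions: TiCl4/Ti(Oi-Pr)4 (3:1), i-Pr2NEt, CH2Cl2, −78 → 0 °C; then 12, 0 °C
Reagents that add atoms: none
Why: Soft enolisation gives the chelated Z-enolate 13, and methyl acrylate should add to the face opposite the auxiliary benzyl group (auxiliary-controlled titanium enolate Michael addition), which forms C3–C4 and sets C3 as R.

Step 9
Reactants: 14 methyl (4R)-4-Ar-5-[(4R)-4-benzyl-2-oxo-1,3-oxazolidin-3-yl]-5-oxopentanoate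
Product: 16 (5R)-5-Ar-oxan-2-one, via hydroxy ester 15 (not isolated)
Conditions: NaBH4, THF/H2O (4:1), 0 °C → rt; then PPTS (cat.), PhMe, 50 °C
Reagents that add atoms: none
Why: Borohydride reduces only the activated imide carbonyl (reductive auxiliary removal, ester untouched, no enolisation at C3), and the resulting δ-hydroxy ester lactonises under mild acid catalysis.

Step 10
Reactants: 16 (5R)-5-Ar-oxan-2-one
Product: 17 (4R)-4-Ar-5-hydroxy-N-methoxy-N-methylpentanamide
Conditions: MeNH(OMe)·HCl, i-PrMgCl, THF, −20 → 0 °C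
Reagents that add atoms: N,O-dimethylhydroxylamine hydrochloride, CNOC.Cl
Why: Aminolysis of the lactone by the magnesium amide (Weinreb amide formation) frees the C2 hydroxyl and leaves C7 as an acyl donor that resists the neighbouring alkoxide in the next step.

Step 11
Reactants: 17 (4R)-4-Ar-5-hydroxy-N-methoxy-N-methylpentanamide; 18 trichloroethylene
Product: 19 (4R)-4-Ar-5-[(E)-1,2-dichloroethenyloxy]-N-methoxy-N-methylpentanamide
Conditions: KH (1.05 equiv), THF, 0 °C; then 18, −40 °C → rt
Reagents that add atoms: none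
Why: The potassium alkoxide eliminates HCl from trichloroethylene and adds anti to the dichloroethyne so formed, the standard entry from an alcohol to a 1,2-dichlorovinyl ether, which forms the O1–C8a bond.

Step 12
Reactants: 20 2,2-dimethylbut-3-enoic acid
Product: 21 2,2-dimethylbut-3-en-1-ol
Conditions: LiAlH4, Et2O, 0 °C → rt
Reagents that add atoms: none
Why: Hydride reduction of the carboxylic acid gives the primary alcohol, and the isolated vinyl group is inert to LiAlH4.

Step 13
Reactants: 21 2,2-dimethylbut-3-en-1-ol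
Product: 22 2,2-dimethylbut-3-enal
Conditions: Dess–Martin periodinane, CH2Cl2, rt; careful distillation, used as a concentrated solution
Reagents that add atoms: none
Why: Dess–Martin oxidation gives the non-enolisable aldehyde without over-oxidation, and its volatility is handled by using it in solution.

Step 14
Reactants: 22 2,2-dimethylbut-3-enal
Product: 23 (E)-1-iodo-3,3-dimethylpenta-1,4-diene
Conditions: CrCl2, CHI3, THF, 0 °C → rt
Reagents that add atoms: iodoform, IC(I)I
Why: Takai olefination (gem-dichromium reagent from CHI3 and CrCl2) converts the α-branched aldehyde into the vinyl iodide with the E preference typical of hindered aldehydes.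

Step 15
Reactants: 19 (4R)-4-Ar-5-[(E)-1,2-dichloroethenyloxy]-N-methoxy-N-methylpentanamide; 23 (E)-1-iodo-3,3-dimethylpenta-1,4-diene
Product: 26 (4E,9R)-9-Ar-10-(ethynyloxy)-3,3-dimethyldeca-1,4-dien-6-one, via alkenyllithium 24 (not isolated), via dilithiated adduct 25 (not isolated)
Conditions: 23 (2.6 equiv), t-BuLi (5.2 equiv), Et2O, −78 °C; add to 19, THF, −78 °C; then n-BuLi (2.0 equiv), −78 → −50 °C; MeOH, −78 °C; pH 7 phosphate buffer
Reagents that add atoms: none
Why: The alkenyllithium adds to the Weinreb amide to give a chelated tetrahedral adduct that masks the ketone, while the excess organolithium removes HCl from the dichlorovinyl ether and exchanges the remaining chlorine for lithium (alkynyl ether synthesis from 1,2-dichlorovinyl ethers), so that quenching releases the E-enone (C7–C5 bond) and the terminal ethynyl ether together.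

Step 16
Reactants: 26 (4E,9R)-9-Ar-10-(ethynyloxy)-3,3-dimethyldeca-1,4-dien-6-one
Product: 28 (4E,9R)-9-Ar-7-diazo-10-(ethynyloxy)-3,3-dimethyldeca-1,4-dien-6-one, via trifluoroacetyl ketone 27 (not isolated)
Conditions: LiN(SiMe3)2, THF, −78 °C; CF3CO2CH2CF3; aq. NaH2PO4 work-up; then MsN3, Et3N, H2O (1 equiv), MeCN, rt
Reagents that add atoms: methanesulfonyl azide, CS(=O)(=O)N=[N+]=[N-]
Why: Kinetic deprotonation at C4a (the only enolisable site, since the γ-carbon is quaternary), trifluoroacetylation and deacylative diazo transfer (Regitz-type transfer with loss of the trifluoroacetyl group) should give the α′-diazo enone under conditions mild enough for the enone and the ethynyl ether.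

Step 17
Reactants: 28 (4E,9R)-9-Ar-7-diazo-10-(ethynyloxy)-3,3-dimethyldeca-1,4-dien-6-one
Product: 33 (3R)-3-Ar-6-(2-methylbut-3-en-2-yl)chroman-7-ol, via vinylketene 29 (not isolated), via cyclobutenone 30 (not isolated), via dienylketene 31 (not isolated), via cyclohexadienone 32 (not isolated)
Conditions: hν (medium-pressure Hg lamp, Pyrex filter, >300 nm), ClCH2CH2Cl (0.005 M), 20 °C; then 80 °C in the dark
Reagents that add atoms: none
Why: Proposed new method: direct irradiation of 28 expels N2 and triggers Wolff rearrangement, the dienyl group moving from C7 to C4a (new C4a–C5 bond) to give vinylketene 29, whose ketene C=C adds [2+2] to the tethered ethynyl ether (C8 to C7, C8a to C4a) to give cyclobutenone 30; on warming, 30 opens (4π) to dienylketene 31, which closes by 6π electrocyclisation (C6–C7) to dienone 32 and tautomerises to phenol 33. The closest known reactions are the intermolecular photochemical Danheiser benzannulation of α-diazo enones with alkoxy- and siloxyalkynes and intramolecular ketene–alkyne [2+2] cycloadditions; a tethered ynol ether that builds the chroman in the same operation has not been described. The pyran ring closes in the cycloaddition as C4a–C8a forms (six-membered ring fused to the cyclobutenone through a four-atom tether), and ring A closes in the thermal 6π-electrocyclic step. No stereocentre is created: C3 is untouched, and the transient centres at C4a (in 30) and C6 (in 32) are erased by ring opening and aromatisation. The step needs the ring A regiochemistry and a Wolff shift that outruns 1,2-hydrogen migration from C4; the first is secured because the nucleophilic alkyne terminus C8 must attack the ketene carbonyl carbon, the tether lets only C8a reach C4a and the endocyclic C8a=C4a bond of 31 holds the dienyl arm cis to the ketene, while the second is favoured by direct, metal-free photolysis at high dilution.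

Step 18
Reactants: 33 (3R)-3-Ar-6-(2-methylbut-3-en-2-yl)chroman-7-ol
Product: 34 Manuifolin E, 4-[(3R)-7-hydroxy-6-(2-methylbut-3-en-2-yl)chroman-3-yl]-6-(2-methylbut-3-en-2-yl)benzene-1,3-diol
Conditions: 3 M HCl (aq.), MeOH/THF, 40 °C
Reagents that add atoms: none
Why: Acid-catalysed acetal exchange with methanol should remove both MOM ethers, while the monosubstituted vinyl groups (which would have to give secondary cations) and C3 are left alone.

**Compound list**
1 | 2,4-dihydroxybenzaldehyde | O=Cc1ccc(O)cc1O | starting material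
2 | prenyl bromide (1-bromo-3-methylbut-2-ene) | CC(C)=CCBr | starting material
3 | 2-hydroxy-4-(3-methylbut-2-enyloxy)benzaldehyde | CC(C)=CCOc1ccc(C=O)c(O)c1 | intermediate
4 | 2-(methoxymethoxy)-4-(3-methylbut-2-enyloxy)benzaldehyde | CC(C)=CCOc1ccc(C=O)c(OCOC)c1 | intermediate
5 | 4-hydroxy-2-(methoxymethoxy)-5-(2-methylbut-3-en-2-yl)benzaldehyde | C=CC(C)(C)c1cc(C=O)c(OCOC)cc1O | intermediate
6 | 2,4-bis(methoxymethoxy)-5-(2-methylbut-3-en-2-yl)benzaldehyde | C=CC(C)(C)c1cc(C=O)c(OCOC)cc1OCOC | intermediate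
7 | [2,4-bis(methoxymethoxy)-5-(2-methylbut-3-en-2-yl)phenyl]acetonitrile | C=CC(C)(C)c1cc(CC#N)c(OCOC)cc1OCOC | intermediate
8 | [2,4-bis(methoxymethoxy)-5-(2-methylbut-3-en-2-yl)phenyl]acetic acid | C=CC(C)(C)c1cc(CC(=O)O)c(OCOC)cc1OCOC | intermediate
9 | (R)-4-benzyl-1,3-oxazolidin-2-one | O=C1N[C@H](Cc2ccccc2)CO1 | starting material
10 | mixed anhydride of 8 with pivalic acid | C=CC(C)(C)c1cc(CC(=O)OC(=O)C(C)(C)C)c(OCOC)cc1OCOC | intermediate
11 | (4R)-4-benzyl-3-(Ar-acetyl)-1,3-oxazolidin-2-one | C=CC(C)(C)c1cc(CC(=O)N2[C@H](Cc3ccccc3)COC2=O)c(OCOC)cc1OCOC | intermediate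
12 | methyl acrylate | C=CC(=O)OC | starting material
13 | Ti(Oi-Pr)Cl2 Z-enolate of 11 | CC(C)O[Ti](Cl)(Cl)O/C(=C\c1cc(C(C)(C)C=C)c(OCOC)cc1OCOC)N1[C@H](Cc2ccccc2)COC1=O | intermediate
14 | methyl (4R)-4-Ar-5-[(4R)-4-benzyl-2-oxo-1,3-oxazolidin-3-yl]-5-oxopentanoate | COC(=O)CC[C@H](c1cc(C(C)(C)C=C)c(OCOC)cc1OCOC)C(=O)N1[C@H](Cc2ccccc2)COC1=O | intermediate
15 | methyl (4R)-4-Ar-5-hydroxypentanoate | COC(=O)CC[C@H](c1cc(C(C)(C)C=C)c(OCOC)cc1OCOC)CO | intermediate
16 | (5R)-5-Ar-oxan-2-one | O=C1CC[C@H](c2cc(C(C)(C)C=C)c(OCOC)cc2OCOC)CO1 | intermediate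
17 | (4R)-4-Ar-5-hydroxy-N-methoxy-N-methylpentanamide | CON(C)C(=O)CC[C@H](c1cc(C(C)(C)C=C)c(OCOC)cc1OCOC)CO | intermediate
18 | trichloroethylene | ClC=C(Cl)Cl | starting material
19 | (4R)-4-Ar-5-[(E)-1,2-dichloroethenyloxy]-N-methoxy-N-methylpentanamide | CON(C)C(=O)CC[C@H](c1cc(C(C)(C)C=C)c(OCOC)cc1OCOC)CO/C(Cl)=C\Cl | intermediate
20 | 2,2-dimethylbut-3-enoic acid | C=CC(C)(C)C(=O)O | starting material
21 | 2,2-dimethylbut-3-en-1-ol | C=CC(C)(C)CO | intermediate
22 | 2,2-dimethylbut-3-enal | C=CC(C)(C)C=O | intermediate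
23 | (E)-1-iodo-3,3-dimethylpenta-1,4-diene | C=CC(C)(C)/C=C/I | intermediate
24 | [(E)-3,3-dimethylpenta-1,4-dienyl]lithium | [Li]/C=C/C(C)(C)C=C | intermediate
25 | dilithiated adduct (lithium hemiaminal alkoxide at C7, lithium alkynyl ether at C8) | C=CC(C)(C)/C=C/C(O[Li])(N(C)OC)CC[C@H](c1cc(C(C)(C)C=C)c(OCOC)cc1OCOC)COC#C[Li] | intermediate
26 | (4E,9R)-9-Ar-10-(ethynyloxy)-3,3-dimethyldeca-1,4-dien-6-one | C=CC(C)(C)/C=C/C(=O)CC[C@H](c1cc(C(C)(C)C=C)c(OCOC)cc1OCOC)COC#C | intermediate
27 | 7-trifluoroacetyl derivative of 26 (epimers at C7 of the chain) | C=CC(C)(C)/C=C/C(=O)C(C(=O)C(F)(F)F)C[C@H](c1cc(C(C)(C)C=C)c(OCOC)cc1OCOC)COC#C | intermediate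
28 | (4E,9R)-9-Ar-7-diazo-10-(ethynyloxy)-3,3-dimethyldeca-1,4-dien-6-one | C=CC(C)(C)/C=C/C(=O)C(=[N+]=[N-])C[C@H](c1cc(C(C)(C)C=C)c(OCOC)cc1OCOC)COC#C | intermediate
29 | vinylketene: (4E)-2-[(2R)-2-Ar-3-(ethynyloxy)propyl]-5,5-dimethylhepta-1,3,6-trien-1-one | O=C=C(C[C@H](c1cc(C(C)(C)C=C)c(OCOC)cc1OCOC)COC#C)/C=C/C(C)(C)C=C | intermediate
30 | cyclobutenone: (4R)-4-Ar-6-[(E)-3,3-dimethylpenta-1,4-dienyl]-2-oxabicyclo[4.2.0]oct-1(8)-en-7-one (either configuration at C6) | O=C1C=C2OC[C@@H](c3cc(C(C)(C)C=C)c(OCOC)cc3OCOC)CC12/C=C/C(C)(C)C=C | intermediate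
31 | dienylketene: 2-{(3R)-3-Ar-5-[(E)-3,3-dimethylpenta-1,4-dienyl]-3,4-dihydro-2H-pyran-6-yl}ethenone | O=C=CC1=C(/C=C/C(C)(C)C=C)C[C@H](c2cc(C(C)(C)C=C)c(OCOC)cc2OCOC)CO1 | intermediate
32 | cyclohexadienone: (3R)-3-Ar-6-(2-methylbut-3-en-2-yl)-3,4-dihydro-2H-chromen-7(6H)-one (either configuration at C6) | O=C1C=C2OC[C@@H](c3cc(C(C)(C)C=C)c(OCOC)cc3OCOC)CC2=CC1C(C)(C)C=C | intermediate
33 | (3R)-3-Ar-6-(2-methylbut-3-en-2-yl)chroman-7-ol (2′,4′-bis-O-MOM ether of the target) | C=CC(C)(C)c1cc2c(cc1O)OC[C@@H](c1cc(C(C)(C)C=C)c(OCOC)cc1OCOC)C2 | intermediate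
34 | Manuifolin E | C=CC(C)(C)c1cc2c(cc1O)OC[C@@H](c1cc(C(C)(C)C=C)c(O)cc1O)C2 | target

**Step count**
Total: 18 steps (15 in the main line, 3 for alkenyl iodide 23).
Longest linear sequence: 15 steps (steps 1–11 and 15–18).

**Steps most likely to fail**

1. Step 17 (key step). What may go wrong:
- the Wolff shift may lose to 1,2-hydrogen migration from C4 or to other carbene pathways;
- the enone may isomerise E to Z under light and slow the 6π closure;
- the ketene may dimerise or be trapped before it reaches the alkyne;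
- the ethynyl ether may fragment thermally before it has reacted.

Fallback, from 3 and 11, returning at 33: ring A is brought in preformed and the pyran ring is closed by etherification. Phenol 3 is silylated (t-BuMe2SiCl, imidazole) to 2-(tert-butyldimethylsilyloxy)-4-(3-methylbut-2-enyloxy)benzaldehyde F1. Reduction (NaBH4, MeOH) gives the benzyl alcohol F2, and CBr4/PPh3 gives the benzyl bromide F3. The sodium enolate of 11 (NaN(SiMe3)2, THF, −78 °C) is alkylated with F3 on the face opposite the auxiliary benzyl group, giving the (2R)-imide F4. NaBH4 (THF/H2O) removes the auxiliary to give the (2R)-alcohol F5, and Bu4NF frees the ring A phenol to give the phenol alcohol F6. Mitsunobu etherification (PPh3, diisopropyl azodicarboxylate) closes the pyran ring to the (3R)-7-prenyloxyisoflavan F7. Aromatic Claisen rearrangement (PhNEt2, 190 °C) is expected to place the 1,1-dimethylallyl group at C6, since C8 lies between O1 and O7, and gives 33.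

2. Step 15. What may go wrong:
- the tetrahedral adduct may collapse early, so that n-BuLi attacks the enone;
- chlorine–lithium exchange may be incomplete;
- the lithium acetylide or methoxide may add to the enone during the quench.

Fallback, from 19, returning at 26: the ketone is carried as its alkoxide instead. i-Bu2AlH (THF, −78 °C) reduces the Weinreb amide to (4R)-4-Ar-5-[(E)-1,2-dichloroethenyloxy]pentanal F8. The alkenylmagnesium reagent made from 24 and MgBr2·OEt2 adds to give the dichlorovinyl allylic alcohol F9 (both carbinol epimers, of no consequence). n-BuLi (3.5 equiv, THF, −78 °C; the first equivalent forms the lithium alkoxide) then converts the dichlorovinyl ether into the ethynyl ether, giving the ethynyl ether allylic alcohol F10 after methanol quench. MnO2 (CH2Cl2, rt) oxidises the allylic alcohol to 26.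

3. Step 8. What may go wrong:
- the titanium Lewis acid may cleave MOM ethers;
- conversion or facial selectivity may be poor with the hindered, electron-rich arylacetyl enolate;
- the acrylate may oligomerise.

Fallback, from 11, returning at 16: C3 is set by enolate alkylation and the chain is completed by alkyne hydration. The sodium enolate of 11 (NaN(SiMe3)2, THF, −78 °C) is alkylated with propargyl bromide on the face opposite the auxiliary benzyl group, giving the (2R)-pent-4-ynoyl imide F11. NaBH4 (THF/H2O) gives (2R)-2-Ar-pent-4-yn-1-ol F12. Cy2BH (2.2 equiv, THF, 0 °C) hydroborates the terminal alkyne in preference to the hindered vinyl group, and NaBO3·4H2O oxidation gives the aldehyde, which closes to the lactol (5R)-5-Ar-oxan-2-ol F13. TEMPO (cat.)/PhI(OAc)2 (CH2Cl2) oxidises F13 to lactone 16.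

**Further compounds**
F1 | step 17 | 2-(tert-butyldimethylsilyloxy)-4-(3-methylbut-2-enyloxy)benzaldehyde | CC(C)=CCOc1ccc(C=O)c(O[Si](C)(C)C(C)(C)C)c1
F2 | step 17 | [2-(tert-butyldimethylsilyloxy)-4-(3-methylbut-2-enyloxy)phenyl]methanol | CC(C)=CCOc1ccc(CO)c(O[Si](C)(C)C(C)(C)C)c1
F3 | step 17 | 1-(bromomethyl)-2-(tert-butyldimethylsilyloxy)-4-(3-methylbut-2-enyloxy)benzene | CC(C)=CCOc1ccc(CBr)c(O[Si](C)(C)C(C)(C)C)c1
F4 | step 17 | (4R)-4-benzyl-3-{(2R)-2-Ar-3-[2-(tert-butyldimethylsilyloxy)-4-(3-methylbut-2-enyloxy)phenyl]propanoyl}-1,3-oxazolidin-2-one | CC(C)=CCOc1ccc(C[C@H](c2cc(C(C)(C)C=C)c(OCOC)cc2OCOC)C(=O)N2[C@H](Cc3ccccc3)COC2=O)c(O[Si](C)(C)C(C)(C)C)c1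
F5 | step 17 | (2R)-2-Ar-3-[2-(tert-butyldimethylsilyloxy)-4-(3-methylbut-2-enyloxy)phenyl]propan-1-ol | CC(C)=CCOc1ccc(C[C@H](c2cc(C(C)(C)C=C)c(OCOC)cc2OCOC)CO)c(O[Si](C)(C)C(C)(C)C)c1
F6 | step 17 | 2-[(2R)-2-Ar-3-hydroxypropyl]-5-(3-methylbut-2-enyloxy)phenol | CC(C)=CCOc1ccc(C[C@H](c2cc(C(C)(C)C=C)c(OCOC)cc2OCOC)CO)c(O)c1
F7 | step 17 | (3R)-3-Ar-7-(3-methylbut-2-enyloxy)chroman | CC(C)=CCOc1ccc2c(c1)OC[C@@H](c1cc(C(C)(C)C=C)c(OCOC)cc1OCOC)C2
F8 | step 15 | (4R)-4-Ar-5-[(E)-1,2-dichloroethenyloxy]pentanal | O=CCC[C@H](c1cc(C(C)(C)C=C)c(OCOC)cc1OCOC)CO/C(Cl)=C\Cl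
F9 | step 15 | (4E,9R)-9-Ar-10-[(E)-1,2-dichloroethenyloxy]-3,3-dimethyldeca-1,4-dien-6-ol | C=CC(C)(C)/C=C/C(O)CC[C@H](c1cc(C(C)(C)C=C)c(OCOC)cc1OCOC)CO/C(Cl)=C\Cl
F10 | step 15 | (4E,9R)-9-Ar-10-(ethynyloxy)-3,3-dimethyldeca-1,4-dien-6-ol | C=CC(C)(C)/C=C/C(O)CC[C@H](c1cc(C(C)(C)C=C)c(OCOC)cc1OCOC)COC#C
F11 | step 8 | (4R)-4-benzyl-3-[(2R)-2-Ar-pent-4-ynoyl]-1,3-oxazolidin-2-one | C#CC[C@H](c1cc(C(C)(C)C=C)c(OCOC)cc1OCOC)C(=O)N1[C@H](Cc2ccccc2)COC1=O
F12 | step 8 | (2R)-2-Ar-pent-4-yn-1-ol | C#CC[C@H](c1cc(C(C)(C)C=C)c(OCOC)cc1OCOC)CO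
F13 | step 8 | (5R)-5-Ar-oxan-2-ol (both anomers) | OC1CC[C@H](c2cc(C(C)(C)C=C)c(OCOC)cc2OCOC)CO1
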